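**Retrosynthetic overview**
- The target is a (2S)-flavanone (rings A, C, B) joined through C5' of ring B to C8'' of apigenin; the last step is hydrogenolysis of seven benzyl ethers.
- Flavanone rings A and C are disconnected together at O1–C8a and C4–C4a: 3,5-bis(benzyloxy)benzyne (ring A) is annulated onto a (3S)-β-silyloxy Weinreb amide, and ring C closes when the C4a carbanion attacks C4.
- Enabling feature: the 1,3-relationship of O1 and the C4 carbonyl across C2–C3, and the meta-dioxygenated ring A, whose O5 next to C4a polarizes the C4a–C8a aryne so that O1 bonds to C8a and the carbanion forms at C4a.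
- C2 is set by asymmetric transfer hydrogenation of a β-keto ester and is not touched again; the C5'–C8'' biaryl bond comes from Suzuki coupling of a ring B boronate with 8-iodo-tri-O-benzylapigenin.
- Ring order: flavone pyranone ring (Claisen–Schmidt, I2/DMSO), then the biaryl bond, then rings A and C of the flavanone in the key step.

Key step: step 14

Assumptions: the (S,S)-TsDPEN catalyst in step 7 is taken to give the (S)-carbinol as it does with aryl methyl ketones (otherwise the (R,R) catalyst is used); the biaryl axis is taken as freely rotating, as the target is drawn without axial chirality; compounds 1, 4, 7 and 15 are taken as commercial.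

**Route**

Step 1
Reactants: 1 1-(2,4,6-trihydroxyphenyl)ethanone
Product: 2 1-[2,4-bis(benzyloxy)-6-hydroxyphenyl]ethanone
Conditions: BnBr (2.1 equiv), K2CO3, DMF, 23 °C
Reagents that add atoms: benzyl bromide BrCc1ccccc1
Why: Williamson etherification, in which the hydroxyl hydrogen-bonded to the acetyl carbonyl is the least nucleophilic and should stay free.

Step 2
Reactants: 2 1-[2,4-bis(benzyloxy)-6-hydroxyphenyl]ethanone
Product: 3 1-[4,6-bis(benzyloxy)-2-hydroxy-3-iodophenyl]ethanone
Conditions: NIS (1.05 equiv), TFA (cat.), MeCN, 0 to 23 °C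
Reagents that add atoms: N-iodosuccinimide O=C1CCC(=O)N1I
Why: Electrophilic aromatic iodination should go ortho to the free phenol (C3), the less hindered open position since C5 is flanked by two benzyloxy groups; this carbon becomes C8 of the flavone.

Step 3
Reactants: 3 1-[4,6-bis(benzyloxy)-2-hydroxy-3-iodophenyl]ethanone; 4 4-(benzyloxy)benzaldehyde
Product: 5 (E)-1-[4,6-bis(benzyloxy)-2-hydroxy-3-iodophenyl]-3-[4-(benzyloxy)phenyl]prop-2-en-1-one
Conditions: KOH, EtOH/THF, 23 °C
Reagents that add atoms: none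
Why: Claisen–Schmidt condensation of a methyl ketone with a non-enolizable aldehyde should give the E chalcone under thermodynamic control.

Step 4
Reactants: 5 (E)-1-[4,6-bis(benzyloxy)-2-hydroxy-3-iodophenyl]-3-[4-(benzyloxy)phenyl]prop-2-en-1-one
Product: 6 5,7-bis(benzyloxy)-2-[4-(benzyloxy)phenyl]-8-iodo-4H-chromen-4-one
Conditions: I2 (10 mol %), DMSO, 130 °C
Reagents that add atoms: none
Why: Iodine-catalysed oxidative cyclization of a 2'-hydroxychalcone (oxa-Michael closure, then dehydrogenation with DMSO as terminal oxidant) should give the flavone with iodine at C8.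

Step 5
Reactants: 7 3-bromo-4,5-dihydroxybenzaldehyde
Product: 8 3,4-bis(benzyloxy)-5-bromobenzaldehyde
Conditions: BnBr (2.3 equiv), K2CO3, DMF, 60 °C
Reagents that add atoms: benzyl bromide BrCc1ccccc1
Why: Williamson etherification of both catechol hydroxyls, with no competing site.

Step 6
Reactants: 8 3,4-bis(benzyloxy)-5-bromobenzaldehyde
Product: 9 ethyl 3-[3,4-bis(benzyloxy)-5-bromophenyl]-3-oxopropanoate
Conditions: ethyl diazoacetate, SnCl2 (10 mol %), CH2Cl2, 23 °C
Reagents that add atoms: ethyl diazoacetate CCOC(=O)C=[N+]=[N-]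
Why: Roskamp homologation, in which Lewis-acid-promoted addition of the diazo ester to the aldehyde and a 1,2-hydride shift with loss of N2 should give the β-keto ester.

Step 7
Reactants: 9 ethyl 3-[3,4-bis(benzyloxy)-5-bromophenyl]-3-oxopropanoate
Product: 10 ethyl (3S)-3-[3,4-bis(benzyloxy)-5-bromophenyl]-3-hydroxypropanoate
Conditions: RuCl[(S,S)-TsDPEN](p-cymene) (1 mol %), HCO2H/Et3N (5:2), DMF, 30 °C
Reagents that add atoms: none
Why: Noyori asymmetric transfer hydrogenation of the aryl ketone, where the CH/π contact between the aryl group and the p-cymene ligand should direct hydride to the face that gives the (S)-carbinol (priority order OH > aryl > CH2 as in 1-arylethanols).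

Step 8
Reactants: 10 ethyl (3S)-3-[3,4-bis(benzyloxy)-5-bromophenyl]-3-hydroxypropanoate
Product: 11 ethyl (3S)-3-[3,4-bis(benzyloxy)-5-(4,4,5,5-tetramethyl-1,3,2-dioxaborolan-2-yl)phenyl]-3-hydroxypropanoate
Conditions: B2pin2, PdCl2(dppf) (5 mol %), KOAc, 1,4-dioxane, 85 °C
Reagents that add atoms: bis(pinacolato)diboron CC1(C)OB(OC1(C)C)B1OC(C)(C)C(C)(C)O1
Why: Miyaura borylation of the aryl bromide under acetate base should tolerate the free hydroxyl and the ester and leave the carbinol center untouched.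

Step 9
Reactants: 6 5,7-bis(benzyloxy)-2-[4-(benzyloxy)phenyl]-8-iodo-4H-chromen-4-one; 11 ethyl (3S)-3-[3,4-bis(benzyloxy)-5-(4,4,5,5-tetramethyl-1,3,2-dioxaborolan-2-yl)phenyl]-3-hydroxypropanoate
Product: 12 ethyl (3S)-3-{3,4-bis(benzyloxy)-5-[5,7-bis(benzyloxy)-2-(4-benzyloxyphenyl)-4-oxo-4H-chromen-8-yl]phenyl}-3-hydroxypropanoate
Conditions: Pd(OAc)2 (5 mol %), SPhos (10 mol %), K3PO4, toluene/H2O (10:1), 80 °C
Reagents that add atoms: none
Why: Suzuki–Miyaura coupling with a bulky electron-rich biarylphosphine should join the doubly ortho-oxygenated C8'' iodide to the ring B boronate, the hindered partner serving as the electrophile.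

Step 10
Reactants: 12 ethyl (3S)-3-{3,4-bis(benzyloxy)-5-[5,7-bis(benzyloxy)-2-(4-benzyloxyphenyl)-4-oxo-4H-chromen-8-yl]phenyl}-3-hydroxypropanoate
Product: 13 (3S)-3-{3,4-bis(benzyloxy)-5-[5,7-bis(benzyloxy)-2-(4-benzyloxyphenyl)-4-oxo-4H-chromen-8-yl]phenyl}-3-hydroxy-N-methoxy-N-methylpropanamide
Conditions: MeNHOMe·HCl, iPrMgCl, THF, −20 °C
Reagents that add atoms: N,O-dimethylhydroxylamine hydrochloride CNOC.Cl
Why: Weinreb amide formation by aminolysis of the ester with the chloromagnesium amide made in the flask, which at −20 °C should leave the flavone and the carbinol center alone.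

Step 11
Reactants: 13 (3S)-3-{3,4-bis(benzyloxy)-5-[5,7-bis(benzyloxy)-2-(4-benzyloxyphenyl)-4-oxo-4H-chromen-8-yl]phenyl}-3-hydroxy-N-methoxy-N-methylpropanamide
Product: 14 (3S)-3-{3,4-bis(benzyloxy)-5-[5,7-bis(benzyloxy)-2-(4-benzyloxyphenyl)-4-oxo-4H-chromen-8-yl]phenyl}-N-methoxy-N-methyl-3-[(trimethylsilyl)oxy]propanamide
Conditions: 1-(trimethylsilyl)imidazole, CH2Cl2, 23 °C
Reagents that add atoms: 1-(trimethylsilyl)imidazole C[Si](C)(C)n1ccnc1
Why: O-silylation of the secondary alcohol with a neutral silyl donor should give a proton-free latent alkoxide for the aryne step once the imidazole is washed out.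

Step 12
Reactants: 15 3,5-bis(benzyloxy)phenol
Product: 16 3,5-bis(benzyloxy)-2-bromophenol
Conditions: NBS (1.0 equiv), CH2Cl2, −78 °C
Reagents that add atoms: N-bromosuccinimide O=C1CCC(=O)N1Br
Why: Low-temperature electrophilic bromination should go ortho to the free phenol (two equivalent positions, hydrogen-bond-assisted delivery) and stop at the monobromide.

Step 13
Reactants: 16 3,5-bis(benzyloxy)-2-bromophenol
Product: 19 3,5-bis(benzyloxy)-2-(trimethylsilyl)phenyl trifluoromethanesulfonate, via O-trimethylsilyl ether 17 (not isolated), via lithium silylphenolate 18 (not isolated)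
Conditions: HMDS, THF, 70 °C; n-BuLi, THF, −100 °C; Tf2O, −100 to 23 °C
Reagents that add atoms: hexamethyldisilazane C[Si](C)(C)N[Si](C)(C)C; trifluoromethanesulfonic anhydride O=S(=O)(OS(=O)(=O)C(F)(F)F)C(F)(F)F
Why: O-silylation, bromine–lithium exchange, retro-Brook 1,3-migration of silicon from O to C and O-triflation of the phenolate is the standard sequence to an ortho-silylaryl triflate.

Step 14
Reactants: 14 (3S)-3-{3,4-bis(benzyloxy)-5-[5,7-bis(benzyloxy)-2-(4-benzyloxyphenyl)-4-oxo-4H-chromen-8-yl]phenyl}-N-methoxy-N-methyl-3-[(trimethylsilyl)oxy]propanamide; 19 3,5-bis(benzyloxy)-2-(trimethylsilyl)phenyl trifluoromethanesulfonate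
Product: 22 (2S)-5,7-bis(benzyloxy)-2-{3,4-bis(benzyloxy)-5-[5,7-bis(benzyloxy)-2-(4-benzyloxyphenyl)-4-oxo-4H-chromen-8-yl]phenyl}-2,3-dihydro-4H-chromen-4-one, via 3,5-bis(benzyloxy)benzyne 20 (not isolated), via potassium hemiaminal alkoxide 21 (not isolated)
Conditions: KF, 18-crown-6, THF, 0 to 23 °C (19 added slowly); then AcOH, H2O, 0 °C
Reagents that add atoms: none
Why: Proposed new method: fluoride cleaves the O–Si bond of 14 and converts 19 into aryne 20, the C3 alkoxide adds to the aryne carbon remote from the benzyloxy group, and the resulting ortho-aryl carbanion attacks the Weinreb amide carbonyl to give the tetrahedral adduct 21, which releases the ketone only on acidic work-up. The closest known reaction types are the annulation of arynes with salicylate esters to xanthones (O-arylation followed by intramolecular acyl substitution), aryne insertion into the N–C(O) bond of β-lactams, and the cyclization of ortho-lithiated aryl ethers onto Weinreb amides to chroman-4-ones; what is new is the aliphatic β-silyloxy amide as the partner. Ring C closes by 6-exo-trig attack of the C4a carbanion on C4, after the intermolecular O1–C8a bond has attached ring A. No stereocenter is created in the product: C2 keeps its (S) configuration because the C2–O bond is never broken, and the transient C4 center of 21 is lost on hydrolysis. The step needs regioselective addition to the unsymmetrical aryne, secured by the benzyloxy group next to one aryne carbon (inductive stabilization of the carbanion at C4a, attack at the less hindered C8a), and acyl attack in preference to protonation, secured by the aprotic silyl ether mode and the 1,3-placement of oxygen and carbonyl. Holding the carbonyl as 21 should keep the base-labile flavanone away from fluoride and alkoxide.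

Step 15
Reactants: 22 (2S)-5,7-bis(benzyloxy)-2-{3,4-bis(benzyloxy)-5-[5,7-bis(benzyloxy)-2-(4-benzyloxyphenyl)-4-oxo-4H-chromen-8-yl]phenyl}-2,3-dihydro-4H-chromen-4-one
Product: 23 (2S)-2-{3,4-dihydroxy-5-[5,7-dihydroxy-2-(4-hydroxyphenyl)-4-oxo-4H-chromen-8-yl]phenyl}-5,7-dihydroxy-2,3-dihydro-4H-chromen-4-one
Conditions: H2 (1 atm), Pd/C (10 wt %), THF/MeOH, 23 °C
Reagents that add atoms: none
Why: Hydrogenolysis of the seven aryl benzyl ethers under neutral conditions should leave the C2 stereocenter, the flavanone ketone and the flavone enone intact.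

**Compound list**

1 | 1-(2,4,6-trihydroxyphenyl)ethanone | CC(=O)c1c(O)cc(O)cc1O | starting material
2 | 1-[2,4-bis(benzyloxy)-6-hydroxyphenyl]ethanone | CC(=O)c1c(O)cc(OCc2ccccc2)cc1OCc1ccccc1 | intermediate
3 | 1-[4,6-bis(benzyloxy)-2-hydroxy-3-iodophenyl]ethanone | CC(=O)c1c(O)c(I)c(OCc2ccccc2)cc1OCc1ccccc1 | intermediate
4 | 4-(benzyloxy)benzaldehyde | O=Cc1ccc(OCc2ccccc2)cc1 | starting material
5 | (E)-1-[4,6-bis(benzyloxy)-2-hydroxy-3-iodophenyl]-3-[4-(benzyloxy)phenyl]prop-2-en-1-one | O=C(/C=C/c1ccc(OCc2ccccc2)cc1)c1c(O)c(I)c(OCc2ccccc2)cc1OCc1ccccc1 | intermediate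
6 | 5,7-bis(benzyloxy)-2-[4-(benzyloxy)phenyl]-8-iodo-4H-chromen-4-one | O=c1cc(-c2ccc(OCc3ccccc3)cc2)oc2c(I)c(OCc3ccccc3)cc(OCc3ccccc3)c12 | intermediate
7 | 3-bromo-4,5-dihydroxybenzaldehyde | O=Cc1cc(O)c(O)c(Br)c1 | starting material
8 | 3,4-bis(benzyloxy)-5-bromobenzaldehyde | O=Cc1cc(OCc2ccccc2)c(OCc2ccccc2)c(Br)c1 | intermediate
9 | ethyl 3-[3,4-bis(benzyloxy)-5-bromophenyl]-3-oxopropanoate | CCOC(=O)CC(=O)c1cc(OCc2ccccc2)c(OCc2ccccc2)c(Br)c1 | intermediate
10 | ethyl (3S)-3-[3,4-bis(benzyloxy)-5-bromophenyl]-3-hydroxypropanoate | CCOC(=O)C[C@H](O)c1cc(OCc2ccccc2)c(OCc2ccccc2)c(Br)c1 | intermediate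
11 | ethyl (3S)-3-[3,4-bis(benzyloxy)-5-(4,4,5,5-tetramethyl-1,3,2-dioxaborolan-2-yl)phenyl]-3-hydroxypropanoate | CCOC(=O)C[C@H](O)c1cc(OCc2ccccc2)c(OCc2ccccc2)c(B2OC(C)(C)C(C)(C)O2)c1 | intermediate
12 | ethyl (3S)-3-{3,4-bis(benzyloxy)-5-[5,7-bis(benzyloxy)-2-(4-benzyloxyphenyl)-4-oxo-4H-chromen-8-yl]phenyl}-3-hydroxypropanoate | CCOC(=O)C[C@H](O)c1cc(OCc2ccccc2)c(OCc2ccccc2)c(-c2c(OCc3ccccc3)cc(OCc3ccccc3)c3c(=O)cc(-c4ccc(OCc5ccccc5)cc4)oc23)c1 | intermediate
13 | (3S)-3-{3,4-bis(benzyloxy)-5-[5,7-bis(benzyloxy)-2-(4-benzyloxyphenyl)-4-oxo-4H-chromen-8-yl]phenyl}-3-hydroxy-N-methoxy-N-methylpropanamide | CON(C)C(=O)C[C@H](O)c1cc(OCc2ccccc2)c(OCc2ccccc2)c(-c2c(OCc3ccccc3)cc(OCc3ccccc3)c3c(=O)cc(-c4ccc(OCc5ccccc5)cc4)oc23)c1 | intermediate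
14 | (3S)-3-{3,4-bis(benzyloxy)-5-[5,7-bis(benzyloxy)-2-(4-benzyloxyphenyl)-4-oxo-4H-chromen-8-yl]phenyl}-N-methoxy-N-methyl-3-[(trimethylsilyl)oxy]propanamide | CON(C)C(=O)C[C@H](O[Si](C)(C)C)c1cc(OCc2ccccc2)c(OCc2ccccc2)c(-c2c(OCc3ccccc3)cc(OCc3ccccc3)c3c(=O)cc(-c4ccc(OCc5ccccc5)cc4)oc23)c1 | intermediate
15 | 3,5-bis(benzyloxy)phenol | Oc1cc(OCc2ccccc2)cc(OCc2ccccc2)c1 | starting material
16 | 3,5-bis(benzyloxy)-2-bromophenol | Oc1cc(OCc2ccccc2)cc(OCc2ccccc2)c1Br | intermediate
17 | [3,5-bis(benzyloxy)-2-bromophenoxy]trimethylsilane | C[Si](C)(C)Oc1cc(OCc2ccccc2)cc(OCc2ccccc2)c1Br | intermediate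
18 | lithium 3,5-bis(benzyloxy)-2-(trimethylsilyl)phenolate | [Li+].[O-]c1cc(OCc2ccccc2)cc(OCc2ccccc2)c1[Si](C)(C)C | intermediate
19 | 3,5-bis(benzyloxy)-2-(trimethylsilyl)phenyl trifluoromethanesulfonate | C[Si](C)(C)c1c(OS(=O)(=O)C(F)(F)F)cc(OCc2ccccc2)cc1OCc1ccccc1 | intermediate
20 | 3,5-bis(benzyloxy)benzyne (3,5-bis(benzyloxy)-1,2-didehydrobenzene) | C1#CC(OCc2ccccc2)=CC(OCc2ccccc2)=C1 | intermediate
21 | potassium (2S)-5,7-bis(benzyloxy)-2-{3,4-bis(benzyloxy)-5-[5,7-bis(benzyloxy)-2-(4-benzyloxyphenyl)-4-oxo-4H-chromen-8-yl]phenyl}-4-[methoxy(methyl)amino]-3,4-dihydro-2H-chromen-4-olate (C4 epimers) | [K+].[O-]C1(N(C)OC)C[C@@H](c2cc(OCc3ccccc3)c(OCc3ccccc3)c(-c3c(OCc4ccccc4)cc(OCc4ccccc4)c4c(=O)cc(-c5ccc(OCc6ccccc6)cc5)oc34)c2)Oc2cc(OCc3ccccc3)cc(OCc3ccccc3)c21 | intermediate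
22 | (2S)-5,7-bis(benzyloxy)-2-{3,4-bis(benzyloxy)-5-[5,7-bis(benzyloxy)-2-(4-benzyloxyphenyl)-4-oxo-4H-chromen-8-yl]phenyl}-2,3-dihydro-4H-chromen-4-one | O=C1C[C@@H](c2cc(OCc3ccccc3)c(OCc3ccccc3)c(-c3c(OCc4ccccc4)cc(OCc4ccccc4)c4c(=O)cc(-c5ccc(OCc6ccccc6)cc5)oc34)c2)Oc2cc(OCc3ccccc3)cc(OCc3ccccc3)c21 | intermediate
23 | (2S)-2-{3,4-dihydroxy-5-[5,7-dihydroxy-2-(4-hydroxyphenyl)-4-oxo-4H-chromen-8-yl]phenyl}-5,7-dihydroxy-2,3-dihydro-4H-chromen-4-one (CNP0204144.1) | O=C1C[C@@H](c2cc(O)c(O)c(-c3c(O)cc(O)c4c(=O)cc(-c5ccc(O)cc5)oc34)c2)Oc2cc(O)cc(O)c21 | target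

**Step count and risks**

Total steps: 15. Longest linear sequence: 9 steps (steps 1–4, 9–11, 14, 15).

Steps most likely to fail:

1. Step 14 (proposed new method). The aryl carbanion may be protonated, or may take a proton from C3 and then expel the aryloxide, before it reaches the amide carbonyl. The free alkoxide may undergo retro-aldol cleavage. The tetrahedral adduct may collapse in the flask and expose the flavanone to base, which would erode the configuration at C2. The fallback sets out from 12 and closes the ring in stages by known reactions. Treating 12 with 19, KF and 18-crown-6 in THF at 23 °C, now with the free hydroxyl as proton source, should give by O–H insertion into the aryne (a known etherification of alcohols, with retention at the carbinol carbon) the ethyl (3S)-3-aryl-3-[3,5-bis(benzyloxy)phenoxy]propanoate F1. LiOH in THF/H2O at 0 °C should give the corresponding 3-aryloxypropanoic acid F2. TFAA in CH2Cl2 at 0 °C (intramolecular Friedel–Crafts acylation through the mixed anhydride, onto either of the two equivalent ortho carbons of the trioxygenated ring) should then come back to the route at 22.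

2. Step 9. Oxidative addition and transmetalation at the doubly ortho-oxygenated C8'' position may be slow, so that protodeboronation of 11 and saponification of the ester take over. The fallback reverses the polarity of the coupling and sets out from 6. Miyaura borylation of 6 (B2pin2, PdCl2(dppf), KOAc, 1,4-dioxane, 85 °C) should give the flavone 8-boronic acid pinacol ester F3. This is coupled with bromide 10 under anhydrous conditions (Pd(OAc)2, SPhos, K3PO4, 1,4-dioxane, 90 °C) and comes back to the route at 12, bypassing 11.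

3. Step 15. Over-reduction may occur (hydrogenolysis of the benzylic C2–O1 bond opening ring C, or saturation of the flavone C2''=C3'' bond), and the reaction may stall when partly debenzylated polyphenols precipitate on the catalyst. The fallback replaces reductive cleavage by Lewis-acid dealkylation with a cation scavenger: 22 is treated with BCl3 and pentamethylbenzene in CH2Cl2 at −78 °C and then quenched with MeOH, which should lead from 22 directly to 23 without a new intermediate.

Further compounds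

F1 | step 14 | ethyl (3S)-3-{3,4-bis(benzyloxy)-5-[5,7-bis(benzyloxy)-2-(4-benzyloxyphenyl)-4-oxo-4H-chromen-8-yl]phenyl}-3-[3,5-bis(benzyloxy)phenoxy]propanoate | CCOC(=O)C[C@H](Oc1cc(OCc2ccccc2)cc(OCc2ccccc2)c1)c1cc(OCc2ccccc2)c(OCc2ccccc2)c(-c2c(OCc3ccccc3)cc(OCc3ccccc3)c3c(=O)cc(-c4ccc(OCc5ccccc5)cc4)oc23)c1
F2 | step 14 | (3S)-3-{3,4-bis(benzyloxy)-5-[5,7-bis(benzyloxy)-2-(4-benzyloxyphenyl)-4-oxo-4H-chromen-8-yl]phenyl}-3-[3,5-bis(benzyloxy)phenoxy]propanoic acid | OC(=O)C[C@H](Oc1cc(OCc2ccccc2)cc(OCc2ccccc2)c1)c1cc(OCc2ccccc2)c(OCc2ccccc2)c(-c2c(OCc3ccccc3)cc(OCc3ccccc3)c3c(=O)cc(-c4ccc(OCc5ccccc5)cc4)oc23)c1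
F3 | step 9 | 5,7-bis(benzyloxy)-2-[4-(benzyloxy)phenyl]-8-(4,4,5,5-tetramethyl-1,3,2-dioxaborolan-2-yl)-4H-chromen-4-one | O=c1cc(-c2ccc(OCc3ccccc3)cc2)oc2c(B3OC(C)(C)C(C)(C)O3)c(OCc3ccccc3)cc(OCc3ccccc3)c12
F0 | step 15 | none | none
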